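**Remark on the chemistry (assumption):** the target has no stereogenic centre and its diaryl ether bonds rotate freely, so it is achiral and there is no enantiomer to select; the SMILES is taken as the constitution to be made. An atom-by-atom comparison of the precursor 5, the product 6 and the target shows that all substitution patterns agree, so no structure needed correcting and 5 and 6 are used unchanged.

## Structural features

The molecule is a linear triaryl diether: three benzene rings joined by two diaryl ether oxygens, with no sp3 carbon and no stereocentre. The central ring is fully substituted. Its two aryloxy groups are para to each other (C1, C4), its two bromines are para (C2, C5) and its two hydroxyls are para (C3, C6), so it is a hydroquinone that air or bromine can oxidise to the quinone. Each outer ring is a 2,3,5-tribromo-4-hydroxyphenoxy unit: the hydroxyl at C4 is para to the ether oxygen and sits between two bromines, a third bromine is ortho to the ether oxygen, and one C–H remains. The whole is constitutionally two-fold symmetric, which invites a two-directional synthesis from a central core and two identical arms. Fragile points are the central hydroquinone, the acidic polybromophenols and the eight aryl C–Br bonds, which rule out palladium/hydrogen, organolithiums and strong reductants. The difficulty is regiochemical, not stereochemical: four oxygens and eight bromines must be placed without ambiguity, and two ether bonds must be made to a hexasubstituted ring. The key step exploits the outer-ring carbon C4: an oxygen-bearing carbon para to the ether oxygen and flanked by two bromines has exactly the environment of the formyl-bearing carbon of a 2,6-dibromo-4-halobenzaldehyde, so that carbon can first carry a formyl group and then exchange it for oxygen.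

## Logic of the disconnections

**9 back to 8.** The two central O–H bonds are traced back to O–CH3 bonds. A free hydroquinone would be oxidised by bromine or peracid and would interfere in ether formation, whereas the methyl groups are already present from the first step. Nothing is gained in skeleton, but the central ring becomes inert for the whole sequence. The forward step must cleave two hindered aryl methyl ethers without touching two diaryl ethers and eight C–Br bonds, which calls for a Lewis acid that attacks only at the methyl carbon.

**8 back to 7.** One C–Br bond per outer ring, ortho to the ether oxygen, is cut. In 7 the two open carbons of each outer ring are equivalent and both ortho to the ether oxygen, so there is no regiochemical choice, only a count of one per ring. Postponing this bromine also leaves the ether oxygen conjugated with the outer ring during the migration step and leaves the fluoride-bearing carbon unhindered during ether formation. The gain is an outer ring with local symmetry that matches a commercial building block. The forward step must stop after one substitution per ring and must not oxidise the free phenols.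

**7 back to 6 and 5.** The formate O–C bonds are cut first (trivial). Then, in the retrosynthetic sense, the aryl C4–O bond of each outer ring is replaced by an aryl C4–C(formyl) bond. The reason is that an oxygen substituent at C4 could neither activate the ring for ether formation nor survive it unprotected, while a formyl group does both jobs and arrives with the two flanking bromines. The gain is an inversion of the electronic character of the outer ring, from an electron-rich hydroquinone ether to an electron-poor benzaldehyde. The forward step demands aryl migration in preference to hydride migration at both ends, and a substrate with nothing else that a peracid can oxidise.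

**5 back to 3 and two molecules of 4.** The two aryl C–O bonds on the outer-ring side of the ether oxygens are cut. The central ring cannot act as an electrophile once reduced, whereas the outer carbon is para to a formyl group and carries fluoride. The cut divides the molecule into a symmetric core and two identical arms, the largest possible simplification. The forward step demands that a hindered bis-phenoxide, each oxygen flanked by bromine and methoxy, attacks twice. It also demands that only fluoride leaves and that oxygen is excluded.

**3 back to 2 and 1.** The diol O–H bonds go back to quinone carbonyls (redox only), and the two C–OMe bonds go back to C–Br bonds. 1 is commercial and already holds all six ring carbons, both quinone oxygens and the two bromines that stay. No ring construction and no central bromination is needed. The forward step must replace exactly two bromines, para to each other.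

## Other disconnections considered

**Alternative 1:** Moore ring expansion.
- **Cut:** the central ring is taken apart at carbon–carbon bonds into a four-carbon squarate unit and a two-carbon ynol ether.
- **Forward key step:** the semisquaric aryl ester 3-(4-methoxyphenoxy)cyclobut-3-ene-1,2-dione A1 would add the lithium acetylide of 1-(ethynyloxy)-4-methoxybenzene A2 at its more electrophilic carbonyl. This would give 4-hydroxy-3-(4-methoxyphenoxy)-4-[(4-methoxyphenoxy)ethynyl]cyclobut-2-en-1-one A3. Thermolysis should open A3 to an alkynyl(vinyl)ketene, which closes between the ketene carbon and the aryloxy-bearing alkyne carbon to give 2,5-bis(4-methoxyphenoxy)-1,4-benzoquinone A4.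
- **In its favour:** the para relation of the two aryloxy groups and both central oxygens is fixed by the mechanism, and the step is thermal and reagent-free. It avoids the hindered double substitution on a fully substituted ring, and on that point it is the better plan. The central hydroxyls would come from a simple quinone reduction with no protecting group on the central ring, which is also better than the methyl ethers of the chosen plan.
- **Against it here:** A4 carries no bromine. All eight C–Br bonds would have to be made late by electrophilic substitution. On each outer ring the third bromine must choose between the carbon beside methoxy (needed) and the carbon beside the aryloxy group (wrong), with only a modest electronic bias. Aryl ynol ethers such as A2 are sensitive, and the ring that is built can be bought as 1.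
- **Comparison:** the chosen plan buys six of the eight bromines already in position and adds the last two where no regiochemical choice exists. The count would be about nine steps against seven.

**Alternative 2:** Claisen dimerisation of an aryloxypyruvate.
- **Cut:** the central ring is cut into two three-carbon halves at the two bonds between each aryloxy-bearing carbon and the neighbouring oxygenated carbon.
- **Forward key step:** 2,3,5-tribromo-4-methoxyphenol A5 would be O-alkylated with a 3-halopyruvic ester to give ethyl 3-(2,3,5-tribromo-4-methoxyphenoxy)-2-oxopropanoate A6. Head-to-tail double Claisen condensation of A6 under ethoxide should give 2,5-dihydroxy-3,6-bis(2,3,5-tribromo-4-methoxyphenoxy)-1,4-benzoquinone A7.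
- **In its favour:** all six outer bromines are fixed in A5 before any coupling, which is better than the chosen plan with its one late bromination per ring. Two C–C bonds and a ring form in one operation, and the central ring arrives at the quinone oxidation level without protecting groups.
- **Against it here:** the ketone of an α-keto ester is more electrophilic than its ester, so aldol-type self-condensation to lactone dimers competes with the Claisen pathway. The two enolic hydroxyls of A7 must then be exchanged for bromine by a deoxygenative bromination of a vinylogous acid, a harsh step on an aryloxyquinone. A5 has an unsymmetrical tribromo pattern that itself needs a selective synthesis.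
- **Comparison:** on paper the sequence from A5 is about five steps (alkylation, dimerisation, bromine-for-hydroxyl exchange, reduction, demethylation). That is equal or slightly better in step count only if A5 is in hand. Mechanistically each of its central steps is less secure than the substitution and oxidation chemistry of the chosen plan.

**Alternative 3:** two-directional Robinson-type annulation.
- **Cut:** both outer rings are cut at the bond between the ether-bearing carbon and its CH2 neighbour and at the C2–C3 bond.
- **Forward key step:** the hydroquinone 3 would be O-alkylated with a haloacetaldehyde acetal and unmasked to 2,2'-[(2,5-dibromo-3,6-dimethoxy-1,4-phenylene)bis(oxy)]diacetaldehyde A8. Amine-catalysed Michael addition of A8 to but-3-en-2-one A9 at both ends, followed by aldol condensation, should give 4,4'-[(2,5-dibromo-3,6-dimethoxy-1,4-phenylene)bis(oxy)]bis(cyclohex-2-en-1-one) A10 as a stereoisomer mixture.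
- **In its favour:** the ether bonds are made by substitution at sp3 carbon, which a hindered phenoxide does more readily than attack on an arene, so on that point it is the better plan. No peracid is used, so the question of migratory preference never arises.
- **Against it here:** two benzene rings are built that can be bought. The γ-aryloxy enone in A10 can lose the central aryloxide, either by double-bond migration to an enol ether and hydrolysis or by elimination towards a phenol. The rings must then be dehydrogenated without palladium to 4,4'-[(2,5-dibromo-3,6-dimethoxy-1,4-phenylene)bis(oxy)]diphenol A11 and dibrominated to reach 7.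
- **Comparison:** from 3 to 7 this is five operations against three. After 7 the two plans share the same last two steps, so they are equal there and the alternative gains nothing.

Key step: step 4

## Steps

Step 1
Reactants: 1 bromanil (2,3,5,6-tetrabromo-1,4-benzoquinone)
Product: 2 2,5-dibromo-3,6-dimethoxy-1,4-benzoquinone
Conditions: NaOMe (2.05 equiv), MeOH, 0 °C → rt; filter the precipitate
Reagents that add atoms: sodium methoxide, [Na+].[O-]C
Why: Addition–elimination of methoxide on the tetrahaloquinone (vinylogous acyl substitution); the first methoxy group turns its own enone into a vinylogous ester, so the second methoxide should enter at the carbon para to it, and precipitation of the product from methanol limits further substitution.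

Step 2
Reactants: 2 2,5-dibromo-3,6-dimethoxy-1,4-benzoquinone
Product: 3 2,5-dibromo-3,6-dimethoxybenzene-1,4-diol
Conditions: Na2S2O4, EtOAc/H2O, rt, N2
Reagents that add atoms: none
Why: Dithionite reduction of a quinone to its hydroquinone by two electron transfers; aryl bromides and methyl ethers are inert, and the product is kept under nitrogen and used at once.

Step 3
Reactants: 3 2,5-dibromo-3,6-dimethoxybenzene-1,4-diol (1 equiv); 4 2,6-dibromo-4-fluorobenzaldehyde (2.2 equiv)
Product: 5 4,4'-[(2,5-dibromo-3,6-dimethoxy-1,4-phenylene)bis(oxy)]bis(2,6-dibromobenzaldehyde)
Conditions: K2CO3 (3 equiv), DMAc (degassed), 80 °C, Ar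
Reagents that add atoms: none
Why: Two-fold nucleophilic aromatic substitution (SNAr) in which the para formyl group stabilises the Meisenheimer adduct; fluoride at the unhindered para carbon is far the best nucleofuge, so the bromines beside the formyl group should stay, and exclusion of oxygen keeps the hydroquinone dianion from reverting to 2.

Step 4
Reactants: 5 4,4'-[(2,5-dibromo-3,6-dimethoxy-1,4-phenylene)bis(oxy)]bis(2,6-dibromobenzaldehyde)
Product: 6 [(2,5-dibromo-3,6-dimethoxy-1,4-phenylene)bis(oxy)]bis(2,6-dibromo-4,1-phenylene) diformate
Conditions: mCPBA (3 equiv), CH2Cl2, 0 °C → 40 °C; aq. Na2SO3, brief cold aq. NaHCO3 wash; used crude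
Reagents that add atoms: 3-chloroperoxybenzoic acid (mCPBA), OOC(=O)c1cccc(Cl)c1
Why: Each formyl carbonyl adds the peracid to give a Criegee adduct, and the aryl group then shifts from carbon to the proximal peroxide oxygen as 3-chlorobenzoate leaves, which turns the C4–CHO bond of each outer ring into a C4–O bond (aryl formate). The closest known reaction type is the Baeyer–Villiger (Dakin-type) oxidation of para-alkoxy- and para-aryloxybenzaldehydes to aryl formates. No ring is closed and no stereocentre is created, so only migratory selectivity and chemoselectivity are at stake. Aryl migration has to outrun hydride migration, which would give the benzoic acid; the ether oxygen para to the migrating carbon donates into the electron-deficient transition state, and because the central ring is twisted out of conjugation by its two ortho substituents, that lone pair is available mainly to the outer ring, whose own ortho positions are still unsubstituted at this stage. The two bromines beside the formyl group lower the migratory aptitude by induction, which is why the third bromine of each ring is deliberately not yet present. Chemoselectivity is secured by the substrate: the central ring has no C–H and no free hydroxyl (both oxygens are methyl ethers), and there is no alkene, amine or sulfide for the peracid to attack. The two aldehydes are remote and react independently, so the same argument holds at both ends. The aryl formates are base-labile and are therefore washed only briefly and carried on crude.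

Step 5
Reactants: 6 [(2,5-dibromo-3,6-dimethoxy-1,4-phenylene)bis(oxy)]bis(2,6-dibromo-4,1-phenylene) diformate
Product: 7 4,4'-[(2,5-dibromo-3,6-dimethoxy-1,4-phenylene)bis(oxy)]bis(2,6-dibromophenol)
Conditions: HCl (cat.), MeOH/THF, 25 °C
Reagents that add atoms: none
Why: Acid-catalysed transesterification (methanolysis) of an aryl formate; the formyl ester is highly electrophilic and the 2,6-dibromophenol is a good leaving group, while methyl ethers, diaryl ethers and C–Br bonds are untouched.

Step 6
Reactants: 7 4,4'-[(2,5-dibromo-3,6-dimethoxy-1,4-phenylene)bis(oxy)]bis(2,6-dibromophenol)
Product: 8 4,4'-[(2,5-dibromo-3,6-dimethoxy-1,4-phenylene)bis(oxy)]bis(2,3,6-tribromophenol)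
Conditions: Br2 (2.1 equiv), dry AcOH, 25 → 45 °C, dark; aq. NaHSO3
Reagents that add atoms: bromine, BrBr
Why: Electrophilic aromatic bromination; on each outer ring the carbons ortho and para to the hydroxyl are occupied, the only two open carbons are equivalent and ortho to the ether oxygen, which stabilises the arenium ion, and the central ring has no C–H. After one substitution the ring is deactivated and its last C–H is shielded by the central ring, so one bromine per ring is expected; dry acidic medium keeps any ipso-bromodienone reversible and avoids hydrolysis to a quinone.

Step 7
Reactants: 8 4,4'-[(2,5-dibromo-3,6-dimethoxy-1,4-phenylene)bis(oxy)]bis(2,3,6-tribromophenol)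
Product: 9 3,6-dibromo-2,5-bis(2,3,5-tribromo-4-hydroxyphenoxy)benzene-1,4-diol (CNP0163357.0)
Conditions: BBr3 (6 equiv), CH2Cl2, −78 °C → rt; H2O, aq. Na2S2O4, 0 °C
Reagents that add atoms: none
Why: Lewis acid-mediated cleavage of aryl methyl ethers (boron coordinates the methoxy oxygen, bromide attacks the methyl carbon by SN2); diaryl ether carbons cannot undergo SN2, so both ether links and all C–Br bonds should survive, and the reductive aqueous work-up hydrolyses the borates while keeping the central hydroquinone reduced.

## Compound list

1 | bromanil (2,3,5,6-tetrabromocyclohexa-2,5-diene-1,4-dione) | O=C1C(Br)=C(Br)C(=O)C(Br)=C1Br | starting material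
2 | 2,5-dibromo-3,6-dimethoxycyclohexa-2,5-diene-1,4-dione | O=C1C(Br)=C(OC)C(=O)C(Br)=C1OC | intermediate
3 | 2,5-dibromo-3,6-dimethoxybenzene-1,4-diol | Oc1c(Br)c(OC)c(O)c(Br)c1OC | intermediate
4 | 2,6-dibromo-4-fluorobenzaldehyde | O=Cc1c(Br)cc(F)cc1Br | starting material
5 | 4,4'-[(2,5-dibromo-3,6-dimethoxy-1,4-phenylene)bis(oxy)]bis(2,6-dibromobenzaldehyde) | O=Cc1c(Br)cc(Oc2c(OC)c(Br)c(Oc3cc(Br)c(C=O)c(Br)c3)c(OC)c2Br)cc1Br | intermediate
6 | [(2,5-dibromo-3,6-dimethoxy-1,4-phenylene)bis(oxy)]bis(2,6-dibromo-4,1-phenylene) diformate | O=COc1c(Br)cc(Oc2c(OC)c(Br)c(Oc3cc(Br)c(OC=O)c(Br)c3)c(OC)c2Br)cc1Br | intermediate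
7 | 4,4'-[(2,5-dibromo-3,6-dimethoxy-1,4-phenylene)bis(oxy)]bis(2,6-dibromophenol) | Oc1c(Br)cc(Oc2c(OC)c(Br)c(Oc3cc(Br)c(O)c(Br)c3)c(OC)c2Br)cc1Br | intermediate
8 | 4,4'-[(2,5-dibromo-3,6-dimethoxy-1,4-phenylene)bis(oxy)]bis(2,3,6-tribromophenol) | Oc1c(Br)cc(Oc2c(OC)c(Br)c(Oc3cc(Br)c(O)c(Br)c3Br)c(OC)c2Br)c(Br)c1Br | intermediate
9 | 3,6-dibromo-2,5-bis(2,3,5-tribromo-4-hydroxyphenoxy)benzene-1,4-diol | Oc1c(Br)cc(Oc2c(O)c(Br)c(Oc3cc(Br)c(O)c(Br)c3Br)c(O)c2Br)c(Br)c1Br | target

## Step count and risk assessment

Total step count: 7. Longest linear sequence: 7 steps (1 → 2 → 3 → 5 → 6 → 7 → 8 → 9; compound 4 is purchased).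

**Step 4 (key step).** The most likely failure is hydride migration in the Criegee adduct competing with aryl migration, because the two bromines beside the formyl group make the ring a poorer migrating group; this would divert material to the benzoic acids. Addition of the peracid to the doubly ortho-substituted formyl group may also be slow. The fallback removes the competing hydrogen. It sets out from 5: addition of MeMgBr (THF, −78 → 0 °C, where bromine–magnesium exchange is slow) would give 1,1'-{[(2,5-dibromo-3,6-dimethoxy-1,4-phenylene)bis(oxy)]bis(2,6-dibromo-4,1-phenylene)}diethanol F1 as a diastereomer mixture. Dess–Martin oxidation would give the bis(methyl ketone) 1,1'-{[(2,5-dibromo-3,6-dimethoxy-1,4-phenylene)bis(oxy)]bis(2,6-dibromo-4,1-phenylene)}diethanone F2. Baeyer–Villiger oxidation with peroxytrifluoroacetic acid, in which aryl competes only with methyl, would give [(2,5-dibromo-3,6-dimethoxy-1,4-phenylene)bis(oxy)]bis(2,6-dibromo-4,1-phenylene) diacetate F3. Methanolysis of F3 returns to the route at 7.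

**Step 6.** The most likely failure is over-bromination, because before the first substitution both open positions of each outer ring are equivalent and the selectivity for one bromine rests only on deactivation and shielding. A second risk is oxidative loss of the aryl ether through ipso attack para to the free hydroxyl. The fallback installs the third bromine before the ether bond exists. It sets out from 4: bromination with NBS in concentrated H2SO4 (one type of C–H only, ortho to fluorine and meta to formyl) would give 2,3,6-tribromo-4-fluorobenzaldehyde F4. Substitution of its fluoride by 3 under the conditions of step 3 would give 4,4'-[(2,5-dibromo-3,6-dimethoxy-1,4-phenylene)bis(oxy)]bis(2,3,6-tribromobenzaldehyde) F5. Baeyer–Villiger oxidation would give [(2,5-dibromo-3,6-dimethoxy-1,4-phenylene)bis(oxy)]bis(2,3,6-tribromo-4,1-phenylene) diformate F6, and methanolysis returns to the route at 8. The price is a more hindered ether formation and a less favourable aryl migration on the more electron-poor, more twisted ring.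

**Step 3.** The most likely failures are re-oxidation of the electron-rich hydroquinone dianion by traces of oxygen or by electron transfer, and stalling after the first arylation because the remaining phenoxide is hindered on both sides. The fallback reverses the polarity of ether formation and lets the quinone be the electrophile. It sets out from 4 and 1: hydroxylation of 4 with acetohydroxamic acid/K2CO3 in DMSO (a hydroxide surrogate that avoids Cannizzaro chemistry) would give 2,6-dibromo-4-hydroxybenzaldehyde F7. Two equivalents of its phenoxide should displace two para-disposed bromides of 1 to give 2,5-dibromo-3,6-bis(3,5-dibromo-4-formylphenoxy)cyclohexa-2,5-diene-1,4-dione F8. Dithionite reduction would give 4,4'-[(2,5-dibromo-3,6-dihydroxy-1,4-phenylene)bis(oxy)]bis(2,6-dibromobenzaldehyde) F9, and O-methylation (MeI, K2CO3) returns to the route at 5.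

## Further compounds

F1 | step 4 | 1,1'-{[(2,5-dibromo-3,6-dimethoxy-1,4-phenylene)bis(oxy)]bis(2,6-dibromo-4,1-phenylene)}diethanol (diastereomer mixture) | CC(O)c1c(Br)cc(Oc2c(OC)c(Br)c(Oc3cc(Br)c(C(C)O)c(Br)c3)c(OC)c2Br)cc1Br
F2 | step 4 | 1,1'-{[(2,5-dibromo-3,6-dimethoxy-1,4-phenylene)bis(oxy)]bis(2,6-dibromo-4,1-phenylene)}diethanone | CC(=O)c1c(Br)cc(Oc2c(OC)c(Br)c(Oc3cc(Br)c(C(C)=O)c(Br)c3)c(OC)c2Br)cc1Br
F3 | step 4 | [(2,5-dibromo-3,6-dimethoxy-1,4-phenylene)bis(oxy)]bis(2,6-dibromo-4,1-phenylene) diacetate | CC(=O)Oc1c(Br)cc(Oc2c(OC)c(Br)c(Oc3cc(Br)c(OC(C)=O)c(Br)c3)c(OC)c2Br)cc1Br
F4 | step 6 | 2,3,6-tribromo-4-fluorobenzaldehyde | O=Cc1c(Br)cc(F)c(Br)c1Br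
F5 | step 6 | 4,4'-[(2,5-dibromo-3,6-dimethoxy-1,4-phenylene)bis(oxy)]bis(2,3,6-tribromobenzaldehyde) | O=Cc1c(Br)cc(Oc2c(OC)c(Br)c(Oc3cc(Br)c(C=O)c(Br)c3Br)c(OC)c2Br)c(Br)c1Br
F6 | step 6 | [(2,5-dibromo-3,6-dimethoxy-1,4-phenylene)bis(oxy)]bis(2,3,6-tribromo-4,1-phenylene) diformate | O=COc1c(Br)cc(Oc2c(OC)c(Br)c(Oc3cc(Br)c(OC=O)c(Br)c3Br)c(OC)c2Br)c(Br)c1Br
F7 | step 3 | 2,6-dibromo-4-hydroxybenzaldehyde | O=Cc1c(Br)cc(O)cc1Br
F8 | step 3 | 2,5-dibromo-3,6-bis(3,5-dibromo-4-formylphenoxy)cyclohexa-2,5-diene-1,4-dione | O=Cc1c(Br)cc(OC2=C(Br)C(=O)C(Oc3cc(Br)c(C=O)c(Br)c3)=C(Br)C2=O)cc1Br
F9 | step 3 | 4,4'-[(2,5-dibromo-3,6-dihydroxy-1,4-phenylene)bis(oxy)]bis(2,6-dibromobenzaldehyde) | O=Cc1c(Br)cc(Oc2c(O)c(Br)c(Oc3cc(Br)c(C=O)c(Br)c3)c(O)c2Br)cc1Br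
A1 | alternative 1 | 3-(4-methoxyphenoxy)cyclobut-3-ene-1,2-dione | O=C1C=C(Oc2ccc(OC)cc2)C1=O
A2 | alternative 1 | 1-(ethynyloxy)-4-methoxybenzene | C#COc1ccc(OC)cc1
A3 | alternative 1 | 4-hydroxy-3-(4-methoxyphenoxy)-4-[(4-methoxyphenoxy)ethynyl]cyclobut-2-en-1-one (racemic) | O=C1C=C(Oc2ccc(OC)cc2)C1(O)C#COc1ccc(OC)cc1
A4 | alternative 1 | 2,5-bis(4-methoxyphenoxy)-1,4-benzoquinone | O=C1C=C(Oc2ccc(OC)cc2)C(=O)C=C1Oc1ccc(OC)cc1
A5 | alternative 2 | 2,3,5-tribromo-4-methoxyphenol | Oc1cc(Br)c(OC)c(Br)c1Br
A6 | alternative 2 | ethyl 3-(2,3,5-tribromo-4-methoxyphenoxy)-2-oxopropanoate | CCOC(=O)C(=O)COc1cc(Br)c(OC)c(Br)c1Br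
A7 | alternative 2 | 2,5-dihydroxy-3,6-bis(2,3,5-tribromo-4-methoxyphenoxy)-1,4-benzoquinone | O=C1C(O)=C(Oc2cc(Br)c(OC)c(Br)c2Br)C(=O)C(O)=C1Oc1cc(Br)c(OC)c(Br)c1Br
A8 | alternative 3 | 2,2'-[(2,5-dibromo-3,6-dimethoxy-1,4-phenylene)bis(oxy)]diacetaldehyde | O=CCOc1c(OC)c(Br)c(OCC=O)c(OC)c1Br
A9 | alternative 3 | but-3-en-2-one | C=CC(C)=O
A10 | alternative 3 | 4,4'-[(2,5-dibromo-3,6-dimethoxy-1,4-phenylene)bis(oxy)]bis(cyclohex-2-en-1-one) (stereoisomer mixture) | O=C1C=CC(Oc2c(OC)c(Br)c(OC3C=CC(=O)CC3)c(OC)c2Br)CC1
A11 | alternative 3 | 4,4'-[(2,5-dibromo-3,6-dimethoxy-1,4-phenylene)bis(oxy)]diphenol | Oc1ccc(Oc2c(OC)c(Br)c(Oc3ccc(O)cc3)c(OC)c2Br)cc1
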